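**Retrosynthetic overview**
1. Target 37 comes from acetoxycrenulide 36 by a singlet-oxygen ene reaction; 36 comes from a saturated lactone by selenoxide elimination (butenolide C=C), Wittig olefination (side-chain alkene) and OH-directed Simmons–Smith cyclopropanation.
2. The eight-membered ring (cyclooctenone 24) comes from Claisen ring expansion of a 2-methylene-6-(E)-propenyl-tetrahydropyran 23, itself made by selenoxide elimination.
3. The tetrahydropyran comes from selenoetherification of hydroxy diene 18, which comes from lactol 17 and the three-component adduct 15.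
4. Key bond C8–C9: Michael addition of the lithio azaenolate of hydrazone 7 (from (R)-citronellal) to (5S)-menthyloxyfuranone 11, with the enolate trapped by aldol addition to crotonaldehyde (C6–C7).
5. Ring order: γ-lactone (from 11), temporary tetrahydropyran, eight-membered ring, cyclopropane, butenolide C=C last.

Convention: locants follow the target. C1 = CHOAc, C2 = CH2, C3 = CHMe, C4/C5/C6 = cyclopropane (C5 = CH2), C7/C8 = butenolide α/β carbons, C9 = ring CH bearing the side chain, C10–C14 = side chain, C15 = lactone OCH2 on C8, C16 = lactone C=O on C7. PMB = 4-methoxybenzyl; Men = (1S,2R,5S)-menthyl; rt = room temperature.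

Assumption: the target configuration is the one encoded in the SMILES, which is 1R,3R,4S,6S,9S,10R in these locants.

**Step 1**
Reactants: 1 (R)-citronellal
Product: 2 (6R)-8,8-dimethoxy-2,6-dimethyloct-2-ene
Conditions: HC(OMe)3, MeOH, PPTS (cat.), 0 °C to rt
Reagents that add atoms: trimethyl orthoformate, COC(OC)OC
Why: Acid-catalysed acetalisation (orthoformate as water scavenger, PPTS mild enough to avoid the carbonyl-ene cyclisation of citronellal) masks C1 so that only the alkene is cleaved next, and C10 is untouched.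

**Step 2**
Reactants: 2 (6R)-8,8-dimethoxy-2,6-dimethyloct-2-ene
Product: 4 (4R)-6,6-dimethoxy-4-methylhexan-1-ol, via ozonolysis aldehyde 3 (not isolated)
Conditions: O3, CH2Cl2/MeOH, −78 °C; then NaBH4, −78 °C to rt
Reagents that add atoms: ozone, [O-][O+]=O
Why: Reductive ozonolysis cleaves the trisubstituted alkene and NaBH4 reduces the aldehyde in situ to the C13 alcohol while the acetal is inert.

**Step 3**
Reactants: 4 (4R)-6,6-dimethoxy-4-methylhexan-1-ol
Product: 5 1-({[(4R)-6,6-dimethoxy-4-methylhexyl]oxy}methyl)-4-methoxybenzene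
Conditions: NaH, 4-MeOC6H4CH2Cl, n-Bu4NI (cat.), THF/DMF, 0 °C to rt
Reagents that add atoms: 4-methoxybenzyl chloride, COc1ccc(CCl)cc1
Why: Williamson etherification gives a PMB ether that survives the bases, hydrides, zinc carbenoid and 220 °C used later and is removed oxidatively in step 18.

**Step 4**
Reactants: 5 PMB ether acetal
Product: 6 (3R)-6-[(4-methoxybenzyl)oxy]-3-methylhexanal
Conditions: 1 M HCl, THF, rt
Reagents that add atoms: water, O
Why: Acid-catalysed acetal hydrolysis frees the C1 aldehyde under conditions that leave the PMB ether intact.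

**Step 5**
Reactants: 6 (3R)-6-[(4-methoxybenzyl)oxy]-3-methylhexanal
Product: 7 (E)-N,N-dimethylhydrazone of 6
Conditions: Me2NNH2, MgSO4, CH2Cl2, rt
Reagents that add atoms: 1,1-dimethylhydrazine, CN(C)N
Why: Condensation gives the hydrazone, an aldehyde-level donor for azaenolate (Corey–Enders type) chemistry that keeps C1 at the oxidation level needed in step 9.

**Step 6**
Reactants: 8 furfural
Product: 9 5-hydroxyfuran-2(5H)-one
Conditions: O2, hν (visible), methylene blue (cat.), MeOH, rt
Reagents that add atoms: dioxygen, O=O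
Why: Dye-sensitised photo-oxygenation ([4+2] addition of singlet oxygen to the furan, then methanolysis with loss of the formyl carbon) is the standard route to this hydroxybutenolide.

**Step 7**
Reactants: 9 5-hydroxyfuran-2(5H)-one; 10 (+)-menthol
Product: 11 (5S)-5-[(1S,2R,5S)-menthyloxy]furan-2(5H)-one
Conditions: CSA (cat.), toluene, reflux (Dean–Stark); crystallisation from hexane, mother liquor re-equilibrated with CSA
Reagents that add atoms: none
Why: Acid-catalysed acetalisation gives both C5 epimers and the (5S)-(+)-menthyl acetal is collected by crystallisation while the mother liquor is re-epimerised, so the acetal centre is set by crystallisation-driven epimer selection.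

**Step 8**
Reactants: 7 hydrazone; 11 (5S)-menthyloxyfuranone; 12 (E)-crotonaldehyde
Product: 15 (3R,4S,5S)-3-[(1R,2E)-1-hydroxybut-2-enyl]-4-[(2S,3R)-1-(dimethylhydrazinylidene)-6-(4-methoxybenzyloxy)-3-methylhexan-2-yl]-5-[(1S,2R,5S)-menthyloxy]oxolan-2-one, via lithium azaenolate 13 (not isolated), via lithium lactone enolate 14 (not isolated)
Conditions: 7, LiN(i-Pr)2, THF, 0 °C; −78 °C, add 11; then 12, −78 °C; AcOH quench at −78 °C
Reagents that add atoms: none
Why: Tandem Michael addition–aldol reaction in which the azaenolate adds to C8 anti to the menthyloxy group (8S), crotonaldehyde attacks the resulting (E)-lactone enolate anti to the new C8 substituent (7R) through a Zimmerman–Traxler chair that gives the anti carbinol (6R), and C9 need not be controlled because either epimer converges in step 9.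

**Step 9**
Reactants: 15 Michael–aldol adduct
Product: 17 lactol (6R,7R,8S,9S,10R,15S; C1 anomers) = tetrahydropyran-2-ol ring O–C1–C9–C8–C7–C6 with axial (E)-propenyl at C6 and equatorial (2R)-5-(PMBO)pentan-2-yl at C9 and trans-fused at C7/C8 to the menthyloxy γ-lactone, via hydroxy aldehyde 16 (not isolated)
Conditions: CuCl2, THF/pH 7 phosphate buffer, rt; then DBU (0.1 equiv), CH2Cl2, rt
Reagents that add atoms: water, O
Why: Hydrazone hydrolysis frees the aldehyde, which closes on the C6 hydroxyl (lactolisation), and DBU epimerises C9 through the open aldehyde to the equatorial position on the chair locked by the trans-fused lactone (9S).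

**Step 10**
Reactants: 17 lactol
Product: 18 (3R,4S,5S)-3-[(1R,2E)-1-hydroxybut-2-enyl]-4-[(3S,4R)-7-(4-methoxybenzyloxy)-4-methylhept-1-en-3-yl]-5-[(1S,2R,5S)-menthyloxy]oxolan-2-one
Conditions: Ph3PCH3Br, n-BuLi, THF, 0 °C; add 17, −78 °C to 0 °C
Reagents that add atoms: methyltriphenylphosphonium bromide, C[P+](c1ccccc1)(c1ccccc1)c1ccccc1.[Br-]
Why: Wittig methylenation of the ring-opened lactol turns C1 into the vinyl group and frees the C6 hydroxyl at a temperature where the lithium aldolate does not revert.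

**Step 11**
Reactants: 18 hydroxy diene
Product: 19 2-(phenylselanylmethyl)tetrahydropyran (6R,7R,8S,9S,10R,15S; C1 epimers) with the substituents of 17 and CH2SePh on C1
Conditions: N-(phenylseleno)phthalimide, CSA (cat.), CH2Cl2, 0 °C to rt
Reagents that add atoms: N-(phenylseleno)phthalimide, O=C1c2ccccc2C(=O)N1[Se]c1ccccc1
Why: Phenylselenoetherification proceeds by 6-exo Markovnikov attack of the C6 hydroxyl on the seleniranium ion of the vinyl group (the propenyl seleniranium ion has no nucleophile in reach and reverts), and the new C1 centre is irrelevant because it becomes sp2 in step 14.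

**Step 12**
Reactants: 19 selenoether with menthyloxy lactone
Product: 21 selenoether γ-lactone (6R,7R,8S,9S,10R; C1 epimers) in which C15 is now OCH2, via hydroxy acid 20 (not isolated)
Conditions: KOH, NaBH4, EtOH/H2O, 0 °C to rt; then 2 M HCl to pH 1, rt
Reagents that add atoms: KOH, [K+].[OH-] (its oxygen is partly retained in the lactone carbonyl)
Why: Saponification of the lactone acetal expels menthol and unmasks an aldehyde that NaBH4 reduces at once, and acidification relactonises the hydroxy acid, with C7 and C8 safe because both substituents are equatorial on the tetrahydropyran chair.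

**Step 13**
Reactants: 21 selenoether γ-lactone
Product: 22 selenoxide of 21
Conditions: NaIO4, NaHCO3, THF/MeOH/H2O, 0 °C to rt
Reagents that add atoms: NaIO4, [Na+].[O-]I(=O)(=O)=O
Why: Periodate oxidises selenium chemoselectively and the selenoxide survives at rt because its only β-hydrogen sits on an oxygen-bearing carbon.

**Step 14**
Reactants: 22 selenoxide
Product: 24 (3R,7S,8S,9S,10R)-cyclooct-4-enone (C1 ketone, Z-C4=C6, C3 methyl, trans-fused C7/C8 γ-lactone, C9 side chain), via 2-methylene tetrahydropyran 23 (not isolated)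
Conditions: Et3N, ethyl vinyl ether, N,N-dimethylacetamide, 220 °C, sealed tube
Reagents that add atoms: none
Why: Thermal selenoxide syn-elimination gives the exocyclic enol ether, whose allyl vinyl ether unit undergoes Claisen rearrangement (ring expansion) through a chair-like transition state with the axial (E)-propenyl group, giving the Z ring alkene and transferring chirality from C6 to C3 (3R, methyl trans to the C9 side chain).

**Step 15**
Reactants: 24 cyclooctenone
Product: 25 (1R,3R,7S,8S,9S,10R)-cyclooctenol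
Conditions: LiBH(s-Bu)3, THF, −78 °C; H2O
Reagents that add atoms: none
Why: The bulky hydride reduces the ketone far faster than the lactone and attacks the carbonyl face opposite the branched C9 substituent, giving the (1R)-alcohol cis to the side chain.

**Step 16**
Reactants: 25 cyclooctenol
Product: 26 (1R,3R,4S,6S,7S,8S,9S,10R)-bicyclo[6.1.0]nonanol (cyclopropane CH2 cis to the C1 hydroxyl)
Conditions: Et2Zn, CH2I2, CH2Cl2, −10 °C to rt
Reagents that add atoms: diiodomethane, ICI
Why: Hydroxyl-directed Simmons–Smith (Furukawa) cyclopropanation, in which the zinc alkoxide at C1 delivers the carbenoid across the ring to the same face of the Z-alkene, sets C4 and C6 (4S,6S) stereospecifically.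

**Step 17**
Reactants: 26 cyclopropyl alcohol
Product: 27 C1 tert-butyldimethylsilyl ether of 26
Conditions: TBSOTf, 2,6-lutidine, CH2Cl2, −78 °C to 0 °C
Reagents that add atoms: tert-butyldimethylsilyl triflate, CC(C)(C)[Si](C)(C)OS(=O)(=O)C(F)(F)F
Why: Silylation protects the hindered C1 hydroxyl as an ether that withstands DDQ, Dess–Martin oxidation, ylide and amide base.

**Step 18**
Reactants: 27 silyl ether
Product: 28 C13 primary alcohol
Conditions: DDQ, CH2Cl2/pH 7 buffer, 0 °C to rt
Reagents that add atoms: none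
Why: Oxidative debenzylation by DDQ touches only the electron-rich PMB ether.

**Step 19**
Reactants: 28 primary alcohol
Product: 29 C13 aldehyde
Conditions: Dess–Martin periodinane, NaHCO3, CH2Cl2, rt
Reagents that add atoms: none
Why: Dess–Martin oxidation gives the aldehyde under buffered, non-epimerising conditions.

**Step 20**
Reactants: 29 aldehyde
Product: 30 side-chain alkene (C13=C14 with two methyl groups on C14)
Conditions: i-PrPPh3I, n-BuLi, THF, 0 °C; add 29, −78 °C to 0 °C
Reagents that add atoms: isopropyltriphenylphosphonium iodide, CC(C)[P+](c1ccccc1)(c1ccccc1)c1ccccc1.[I-]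
Why: Wittig olefination with the non-stabilised isopropylidene ylide installs the trisubstituted alkene only now, after the selenium electrophile of step 11 and the cyclopropanation that it would not have survived.

**Step 21**
Reactants: 30 lactone
Product: 32 (7S)-7-phenylselanyl lactone (SePh syn to H8), via lithium enolate 31 (not isolated)
Conditions: LiN(i-Pr)2, THF, −78 °C; PhSeBr, −78 °C
Reagents that add atoms: phenylselenenyl bromide, Br[Se]c1ccccc1
Why: Kinetic deprotonation at C7 (the only acidic C–H) and enolate selenenylation, with PhSeBr entering anti to the C9 ring branch on C8 and therefore syn to H8.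

**Step 22**
Reactants: 32 selenide
Product: 34 butenolide silyl ether (C7=C8), via selenoxide 33 (not isolated)
Conditions: mCPBA (1.05 equiv), CH2Cl2, −78 °C; then i-Pr2NH, −78 °C to rt
Reagents that add atoms: none
Why: Oxidation at −78 °C is selective for selenium over the alkene and selenoxide syn-elimination can only take H8 (the other β-hydrogen is on the cyclopropane), giving the tetrasubstituted butenolide.

**Step 23**
Reactants: 34 butenolide silyl ether
Product: 35 (1R,3R,4S,6S,9S,10R)-C1 alcohol (deacetyl acetoxycrenulide)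
Conditions: HF·pyridine, pyridine/THF, 0 °C to rt
Reagents that add atoms: none
Why: Buffered fluoride desilylation leaves butenolide, cyclopropane and alkene intact.

**Step 24**
Reactants: 35 alcohol
Product: 36 acetoxycrenulide
Conditions: Ac2O, DMAP (cat.), pyridine, CH2Cl2, rt
Reagents that add atoms: acetic anhydride, CC(=O)OC(C)=O
Why: DMAP-catalysed acetylation of the secondary alcohol with retention at C1.

**Step 25**
Reactants: 36 acetoxycrenulide
Product: 37 target CNP0205234.1
Conditions: O2, hν (visible), tetraphenylporphyrin (cat.), CH2Cl2, 0 °C; SiO2 chromatography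
Reagents that add atoms: dioxygen, O=O
Why: Schenck ene reaction of singlet oxygen with the electron-rich side-chain alkene (the butenolide alkene is too electron-poor) abstracts a C12 hydrogen, shifts the double bond to (E)-C12=C13 and places OOH on C14, and the regioisomeric secondary hydroperoxide (about half of the product) is removed by chromatography.

**Compound list**
1 | (R)-citronellal, (3R)-3,7-dimethyloct-6-enal | O=CC[C@H](C)CCC=C(C)C | starting material
2 | (6R)-8,8-dimethoxy-2,6-dimethyloct-2-ene | COC(OC)C[C@H](C)CCC=C(C)C | intermediate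
3 | (4R)-6,6-dimethoxy-4-methylhexanal | COC(OC)C[C@H](C)CCC=O | intermediate (not isolated)
4 | (4R)-6,6-dimethoxy-4-methylhexan-1-ol | COC(OC)C[C@H](C)CCCO | intermediate
5 | 1-({[(4R)-6,6-dimethoxy-4-methylhexyl]oxy}methyl)-4-methoxybenzene | COC(OC)C[C@H](C)CCCOCc1ccc(OC)cc1 | intermediate
6 | (3R)-6-[(4-methoxybenzyl)oxy]-3-methylhexanal | O=CC[C@H](C)CCCOCc1ccc(OC)cc1 | intermediate
7 | (E)-N,N-dimethylhydrazone of 6 | CN(C)/N=C/C[C@H](C)CCCOCc1ccc(OC)cc1 | intermediate
8 | furfural | O=Cc1ccco1 | starting material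
9 | 5-hydroxyfuran-2(5H)-one | O=C1C=CC(O)O1 | intermediate
10 | (+)-menthol, (1S,2R,5S) | O[C@H]1C[C@@H](C)CC[C@@H]1C(C)C | starting material
11 | (5S)-5-[(1S,2R,5S)-menthyloxy]furan-2(5H)-one | O=C1C=C[C@@H](O[C@H]2C[C@@H](C)CC[C@@H]2C(C)C)O1 | intermediate
12 | (E)-crotonaldehyde | C/C=C/C=O | starting material
13 | lithium azaenolate of 7 | [Li]N(N(C)C)/C=C/[C@H](C)CCCOCc1ccc(OC)cc1 | intermediate (not isolated)
14 | lithium lactone enolate formed by Michael addition (8S,9S,10R,15S) | [Li]OC1=C[C@H]([C@@H](/C=N/N(C)C)[C@H](C)CCCOCc3ccc(OC)cc3)[C@@H](O[C@H]2C[C@@H](C)CC[C@@H]2C(C)C)O1 | intermediate (not isolated)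
15 | Michael–aldol adduct (6R,7R,8S,9S,10R,15S); any C9 epimer is carried on and converged in step 9 | C/C=C/[C@@H](O)[C@@H]1C(=O)O[C@H](O[C@H]2C[C@@H](C)CC[C@@H]2C(C)C)[C@H]1[C@@H](/C=N/N(C)C)[C@H](C)CCCOCc3ccc(OC)cc3 | intermediate
16 | hydroxy aldehyde (C1 aldehyde of 15) | C/C=C/[C@@H](O)[C@@H]1C(=O)O[C@H](O[C@H]2C[C@@H](C)CC[C@@H]2C(C)C)[C@H]1[C@@H](C=O)[C@H](C)CCCOCc3ccc(OC)cc3 | intermediate (not isolated)
17 | lactol (6R,7R,8S,9S,10R,15S; C1 anomers) | OC1O[C@H](/C=C/C)[C@@H]2C(=O)O[C@H](O[C@H]3C[C@@H](C)CC[C@@H]3C(C)C)[C@H]2[C@@H]1[C@H](C)CCCOCc4ccc(OC)cc4 | intermediate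
18 | hydroxy diene (C9 vinyl, free C6 hydroxyl) | C/C=C/[C@@H](O)[C@@H]1C(=O)O[C@H](O[C@H]2C[C@@H](C)CC[C@@H]2C(C)C)[C@H]1[C@@H](C=C)[C@H](C)CCCOCc3ccc(OC)cc3 | intermediate
19 | 2-(phenylselanylmethyl)tetrahydropyran with menthyloxy lactone (C1 epimers) | C(C1O[C@H](/C=C/C)[C@@H]2C(=O)O[C@H](O[C@H]3C[C@@H](C)CC[C@@H]3C(C)C)[C@H]2[C@@H]1[C@H](C)CCCOCc4ccc(OC)cc4)[Se]c5ccccc5 | intermediate
20 | hydroxy acid (C7 CO2H, C8 CH2OH) | OC(=O)[C@H]1[C@@H](/C=C/C)OC(C[Se]c2ccccc2)[C@@H]([C@H](C)CCCOCc3ccc(OC)cc3)[C@@H]1CO | intermediate (not isolated)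
21 | selenoether γ-lactone (6R,7R,8S,9S,10R; C1 epimers) | C(C1O[C@H](/C=C/C)[C@@H]2C(=O)OC[C@H]2[C@@H]1[C@H](C)CCCOCc3ccc(OC)cc3)[Se]c4ccccc4 | intermediate
22 | selenoxide of 21 | C(C1O[C@H](/C=C/C)[C@@H]2C(=O)OC[C@H]2[C@@H]1[C@H](C)CCCOCc3ccc(OC)cc3)[Se](=O)c4ccccc4 | intermediate
23 | 2-methylene-6-(E)-propenyl tetrahydropyran (6R,7R,8S,9S,10R) | C=C1O[C@H](/C=C/C)[C@@H]2C(=O)OC[C@H]2[C@@H]1[C@H](C)CCCOCc3ccc(OC)cc3 | intermediate (not isolated)
24 | cyclooctenone (3R,7S,8S,9S,10R) | O=C1C[C@@H](C)/C=C\[C@H]2[C@@H](COC2=O)[C@@H]1[C@H](C)CCCOCc3ccc(OC)cc3 | intermediate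
25 | cyclooctenol (1R,3R,7S,8S,9S,10R) | O[C@@H]1C[C@@H](C)/C=C\[C@H]2[C@@H](COC2=O)[C@@H]1[C@H](C)CCCOCc3ccc(OC)cc3 | intermediate
26 | cyclopropyl alcohol (1R,3R,4S,6S,7S,8S,9S,10R) | O[C@@H]1C[C@@H](C)[C@@H]2C[C@@H]2[C@H]3[C@@H](COC3=O)[C@@H]1[C@H](C)CCCOCc4ccc(OC)cc4 | intermediate
27 | C1 TBS ether of 26 | CC(C)(C)[Si](C)(C)O[C@@H]1C[C@@H](C)[C@@H]2C[C@@H]2[C@H]3[C@@H](COC3=O)[C@@H]1[C@H](C)CCCOCc4ccc(OC)cc4 | intermediate
28 | C13 alcohol | CC(C)(C)[Si](C)(C)O[C@@H]1C[C@@H](C)[C@@H]2C[C@@H]2[C@H]3[C@@H](COC3=O)[C@@H]1[C@H](C)CCCO | intermediate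
29 | C13 aldehyde | CC(C)(C)[Si](C)(C)O[C@@H]1C[C@@H](C)[C@@H]2C[C@@H]2[C@H]3[C@@H](COC3=O)[C@@H]1[C@H](C)CCC=O | intermediate
30 | side-chain alkene, saturated lactone | CC(C)(C)[Si](C)(C)O[C@@H]1C[C@@H](C)[C@@H]2C[C@@H]2[C@H]3[C@@H](COC3=O)[C@@H]1[C@H](C)CCC=C(C)C | intermediate
31 | lithium enolate of 30 | CC(C)(C)[Si](C)(C)O[C@@H]1C[C@@H](C)[C@@H]2C[C@@H]2C3=C(O[Li])OC[C@H]3[C@@H]1[C@H](C)CCC=C(C)C | intermediate (not isolated)
32 | (7S)-7-phenylselanyl lactone | CC(C)(C)[Si](C)(C)O[C@@H]1C[C@@H](C)[C@@H]2C[C@@H]2[C@]3([Se]c4ccccc4)[C@@H](COC3=O)[C@@H]1[C@H](C)CCC=C(C)C | intermediate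
33 | selenoxide of 32 | CC(C)(C)[Si](C)(C)O[C@@H]1C[C@@H](C)[C@@H]2C[C@@H]2[C@]3([Se](=O)c4ccccc4)[C@@H](COC3=O)[C@@H]1[C@H](C)CCC=C(C)C | intermediate (not isolated)
34 | butenolide TBS ether | CC(C)(C)[Si](C)(C)O[C@@H]1C[C@@H](C)[C@@H]2C[C@@H]2C3=C(COC3=O)[C@@H]1[C@H](C)CCC=C(C)C | intermediate
35 | deacetyl acetoxycrenulide (1R,3R,4S,6S,9S,10R) | O[C@@H]1C[C@@H](C)[C@@H]2C[C@@H]2C3=C(COC3=O)[C@@H]1[C@H](C)CCC=C(C)C | intermediate
36 | acetoxycrenulide | CC(=O)O[C@@H]1C[C@@H](C)[C@@H]2C[C@@H]2C3=C(COC3=O)[C@@H]1[C@H](C)CCC=C(C)C | intermediate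
37 | CNP0205234.1, the (E)-C12=C13 C14 tertiary hydroperoxide | CC(=O)O[C@@H]1C[C@@H](C)[C@@H]2C[C@@H]2C2=C(COC2=O)[C@@H]1[C@H](C)C/C=C/C(C)(C)OO | target

**Totals**
Total steps: 25. Longest linear sequence: 23 steps (steps 1–5 and 8–25, from (R)-citronellal); steps 6–7 form the two-step furanone branch that joins at step 8.

**Three steps most likely to fail**

Step 8. The lithium lactone enolate may give only a modest anti/syn ratio at the C6 carbinol, and only the anti (6R) isomer places the propenyl group axially for step 14. The fallback sets out from 7 and 11 and comes back at 15. The Michael addition is run alone and quenched with AcOH at −78 °C to give the C7-unsubstituted Michael adduct lactone F1. F1 is re-enolised with LiN(i-Pr)2 (regenerating 14) and transmetallated with (c-C6H11)2BCl to the dicyclohexylboron enolate F2. Crotonaldehyde 12 is added at −78 °C; the tight boron Zimmerman–Traxler chair of the (E)-enolate gives the anti boron aldolate F3, and work-up with pH 7 buffer/MeOH releases 15.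

Step 14. The selenoxide can only eliminate toward the oxygen-bearing carbon, which needs 220 °C, so decomposition or epimerisation at C9 may compete with the Claisen shift. The fallback sets out from 21 and comes back at 24. MeOTf (CH2Cl2, 0 °C) methylates selenium to give the methyl(phenyl)selenonium triflate F4. DBU (CH2Cl2, rt) induces β-elimination of PhSeMe to give enol ether 23, which in this variant is isolated on Et3N-deactivated silica. MeAl(OC6H2-2,6-t-Bu2-4-Br)2 (CH2Cl2, −78 °C) then drives the [3,3] shift at low temperature to give 24.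

Step 15. Face selectivity of hydride addition to the flexible cyclooctenone is not secure, and the C1 configuration also decides the face of the cyclopropanation in step 16. The fallback sets out from 24 and comes back at 25. If hydride enters from the side-chain face (or deliberately with NaBH4/CeCl3 in MeOH), the (1S)-epimeric cyclooctenol F5 is formed. Mitsunobu inversion (4-O2NC6H4CO2H, PPh3, DIAD, toluene, 0 °C to rt) gives the (1R)-4-nitrobenzoate F6, and K2CO3/MeOH at 0 °C cleaves it to 25.

**Further compounds**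
F1 | step 8 | Michael adduct lactone (8S,9S,10R,15S), C7 = CH2 | O=C1C[C@H]([C@@H](/C=N/N(C)C)[C@H](C)CCCOCc3ccc(OC)cc3)[C@@H](O[C@H]2C[C@@H](C)CC[C@@H]2C(C)C)O1
F2 | step 8 | dicyclohexylboron enolate of F1 | C5CCCCC5B(C6CCCCC6)OC1=C[C@H]([C@@H](/C=N/N(C)C)[C@H](C)CCCOCc3ccc(OC)cc3)[C@@H](O[C@H]2C[C@@H](C)CC[C@@H]2C(C)C)O1
F3 | step 8 | dicyclohexylboron aldolate of 15 | C/C=C/[C@@H](OB(C4CCCCC4)C5CCCCC5)[C@@H]1C(=O)O[C@H](O[C@H]2C[C@@H](C)CC[C@@H]2C(C)C)[C@H]1[C@@H](/C=N/N(C)C)[C@H](C)CCCOCc3ccc(OC)cc3
F4 | step 14 | Se-methyl selenonium triflate of 21 | C(C1O[C@H](/C=C/C)[C@@H]2C(=O)OC[C@H]2[C@@H]1[C@H](C)CCCOCc3ccc(OC)cc3)[Se+](C)c4ccccc4.[O-]S(=O)(=O)C(F)(F)F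
F5 | step 15 | (1S)-epimer of cyclooctenol 25 | O[C@H]1C[C@@H](C)/C=C\[C@H]2[C@@H](COC2=O)[C@@H]1[C@H](C)CCCOCc3ccc(OC)cc3
F6 | step 15 | (1R)-4-nitrobenzoate of 25 | O=C(O[C@@H]1C[C@@H](C)/C=C\[C@H]2[C@@H](COC2=O)[C@@H]1[C@H](C)CCCOCc3ccc(OC)cc3)c4ccc(cc4)[N+](=O)[O-]
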